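**Retrosynthetic overview**
1. The last bond is C2'–C3' of the lower triene, made by Stille coupling of vinylstannane 24 with iododienamide 12, which already carries the aminocyclopentenone unit.
2. The upper amide comes from acylating the aza-ylide of α-azidoenone 21 with trienoyl chloride 22.
3. The key disconnection is the ring C2–N bond. Azidoenone 21 comes from the meso bis-epoxy ketone 18 by catalytic azide opening of one of its two mirror-image oxiranes at Cα, followed by β-elimination. This one event fixes the absolute configuration at C4, C5 and C6.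
4. Diepoxide 18 comes from p-quinol 16 by a double OH-directed epoxidation. Quinol 16 comes from p-benzoquinone and (E)-Bu3SnCH=CHLi.
5. Ring order: both carbocycles are bought (benzoquinone, cyclopentane-1,3-dione). The two oxiranes form together in step 8 and one is consumed in step 9. No protecting groups are used.

Assumption: the sense of induction in step 9 is extrapolated from Cr(salen)/azide openings of meso-cycloalkene oxides and points to the (S,S)-catalyst; if the first run gives ent-21, the equally available (R,R)-catalyst is used and nothing else changes. Ring numbering throughout: C1 = C=O, C2 = C–N, C4 = carbinol, C5/C6 = oxirane.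

**Step 1**
Reactants: 1 (E)-4-methylpent-2-enal; 2 triethyl 4-phosphonocrotonate
Product: 4 (2E,4E,6E)-8-methylnona-2,4,6-trienoic acid, via ethyl (2E,4E,6E)-8-methylnona-2,4,6-trienoate 3 (not isolated)
Conditions: 2, LiHMDS, THF, −78 °C; add 1, −78 → 0 °C; then LiOH, MeOH/H2O, rt; 1 M HCl; recrystallise
Reagents that add atoms: lithium hydroxide, [Li+].[OH-]
Why: The vinylogous Horner–Wadsworth–Emmons olefination is E-selective for the new C4=C5 bond and leaves the two existing E-alkenes alone, and saponification in the same pot gives a crystalline acid from which minor Z-isomers are removed.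

**Step 2**
Reactants: 5 ethyl (E)-4-oxobut-2-enoate
Product: 6 ethyl (2E,4E)-5-iodopenta-2,4-dienoate
Conditions: CHI3, CrCl2 (6 equiv), THF, 0 °C
Reagents that add atoms: iodoform, IC(I)I
Why: In the Takai olefination the gem-dichromium reagent adds only to the aldehyde and eliminates to the E-vinyl iodide, and the minor Z isomer is removed by chromatography.

**Step 3**
Reactants: 6 ethyl (2E,4E)-5-iodopenta-2,4-dienoate
Product: 7 (2E,4E)-5-iodopenta-2,4-dienoic acid
Conditions: LiOH, THF/H2O, 0 °C → rt; 1 M HCl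
Reagents that add atoms: lithium hydroxide, [Li+].[OH-]
Why: This is a plain ester saponification, and the vinyl iodide and diene geometry are inert to cold aqueous LiOH.

**Step 4**
Reactants: 8 cyclopentane-1,3-dione
Product: 9 3-hydroxy-2-nitrocyclopent-2-en-1-one (enol of 2-nitrocyclopentane-1,3-dione)
Conditions: fuming HNO3 (1.1 equiv), CH2Cl2, 0 °C
Reagents that add atoms: nitric acid, O[N+](=O)[O-]
Why: Electrophilic nitration of the fully enolised 1,3-dione occurs at C2, its only nucleophilic carbon.

**Step 5**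
Reactants: 9 3-hydroxy-2-nitrocyclopent-2-en-1-one
Product: 10 2-amino-3-hydroxycyclopent-2-en-1-one hydrochloride
Conditions: H2 (1 atm), 10% Pd/C, conc. HCl (1.1 equiv), MeOH, rt
Reagents that add atoms: hydrogen chloride, Cl
Why: Catalytic hydrogenation reduces the nitro group to the amine, which is trapped as its salt so that it neither self-condenses nor air-oxidises.

**Step 6**
Reactants: 7 (2E,4E)-5-iodopenta-2,4-dienoic acid; 10 2-amino-3-hydroxycyclopent-2-en-1-one hydrochloride
Product: 12 (2E,4E)-N-(2-hydroxy-5-oxocyclopent-1-en-1-yl)-5-iodopenta-2,4-dienamide, via (2E,4E)-5-iodopenta-2,4-dienoyl chloride 11 (not isolated)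
Conditions: 7, (COCl)2, cat. DMF, CH2Cl2, 0 °C → rt, evaporate; then 10, Et3N (2.2 equiv), CH2Cl2/DMF, 0 °C → rt
Reagents that add atoms: none
Why: This is an acid chloride N-acylation, and any kinetically formed enol ester moves to nitrogen by O→N acyl shift under the basic conditions.

**Step 7**
Reactants: 13 (E)-1,2-bis(tributylstannyl)ethene; 14 p-benzoquinone
Product: 16 4-hydroxy-4-[(E)-2-(tributylstannyl)ethenyl]cyclohexa-2,5-dien-1-one, via (E)-2-(tributylstannyl)ethenyllithium 15 (not isolated)
Conditions: 13, n-BuLi (1.0 equiv), THF, −78 °C, 1 h; cannulate into 14 (1.5 equiv), THF, −78 °C; sat. NH4Cl at −78 °C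
Reagents that add atoms: none
Why: Tin–lithium exchange retains the E geometry, and inverse addition of the hard vinyllithium to excess quinone at −78 °C gives 1,2-addition to one carbonyl, producing an achiral p-quinol.

**Step 8**
Reactants: 16 4-hydroxy-4-[(E)-2-(tributylstannyl)ethenyl]cyclohexa-2,5-dien-1-one
Product: 18 meso-(2R,3S,4s,5R,6S)-2,3:5,6-diepoxy-4-hydroxy-4-[(E)-2-(tributylstannyl)ethenyl]cyclohexan-1-one (both oxirane O syn to OH), via rac-(4R*,5R*,6S*)-5,6-epoxy-4-hydroxy-4-[(E)-2-(tributylstannyl)ethenyl]cyclohex-2-en-1-one 17 (not isolated)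
Conditions: t-BuOOH (decane, 4 equiv), Triton B (0.2 equiv), THF, 0 °C
Reagents that add atoms: tert-butyl hydroperoxide, CC(C)(C)OO
Why: This is a double Weitz–Scheffer nucleophilic epoxidation in which hydrogen bonding of the peroxide to the C4-OH and shielding of the other face by the stannylvinyl group both send each oxygen syn to OH, setting the relative configuration at C4/C5/C6.

**Step 9**
Reactants: 18 meso-2,3:5,6-diepoxy-4-hydroxy-4-[(E)-2-(tributylstannyl)ethenyl]cyclohexan-1-one
Product: 21 (4R,5R,6S)-2-azido-5,6-epoxy-4-hydroxy-4-[(E)-2-(tributylstannyl)ethenyl]cyclohex-2-en-1-one, via (2S,3S,4S,5R,6S)-2-azido-5,6-epoxy-3,4-dihydroxy-4-[(E)-2-(tributylstannyl)ethenyl]cyclohexan-1-one 19 (not isolated), via 3-O-methanesulfonate of the azidohydrin 20 (not isolated)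
Conditions: (S,S)-(salen)CrN3 (5 mol %), TMSN3 (1.05 equiv), i-PrOH (1.05 equiv), TBME, 0 °C → rt; then same pot, THF, Et3N (3 equiv), MsCl (1.2 equiv), −20 → 0 °C
Reagents that add atoms: azidotrimethylsilane, C[Si](C)(C)N=[N+]=[N-]
Why: Proposed new method: enantiotopic-group-selective azidolysis of a meso bis(α,β-epoxy) ketone followed by β-elimination; the two oxiranes of 18 are mirror images, and each can realistically be attacked only at its carbonyl-flanked carbon (SN2 there is accelerated by the C=O π*, whereas C3/C5 are neopentyl next to quaternary C4); the bimetallic Cr(salen) pathway (one Cr binds the oxirane O, a second Cr–N3 delivers azide anti to it) strongly prefers one absolute sense of carbon in a cis-fused epoxide, so in one oxirane catalyst and substrate preferences coincide (attack at C2) while in the other they oppose (the catalyst would need blocked C5), giving trans-azidohydrin 19 from one oxirane only; mesylation of the secondary C3-OH and E1cB loss of mesylate then erase C2/C3 and leave C4, C5 and C6 with the absolute configuration fixed by the C–N bond formation; any minor enantiomer still carries the matched oxirane and is drained by a second opening, which should raise the ee; the closest known reaction types are the Jacobsen Cr(salen)-catalysed asymmetric ring opening of meso-epoxides with TMSN3/HN3, which tolerates ring ketones, and the racemic α-opening/dehydration of cyclic α,β-epoxy ketones by N, S and halide nucleophiles to 2-hetero-substituted enones.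

**Step 10**
Reactants: 21 (4R,5R,6S)-2-azido-5,6-epoxy-4-hydroxy-4-[(E)-2-(tributylstannyl)ethenyl]cyclohex-2-en-1-one; 4 (2E,4E,6E)-8-methylnona-2,4,6-trienoic acid
Product: 24 (2E,4E,6E)-N-{(4R,5R,6S)-5,6-epoxy-4-hydroxy-1-oxo-4-[(E)-2-(tributylstannyl)ethenyl]cyclohex-2-en-2-yl}-8-methylnona-2,4,6-trienamide, via (2E,4E,6E)-8-methylnona-2,4,6-trienoyl chloride 22 (not isolated), via P,P,P-trimethyl iminophosphorane of the 2-aminoenone 23 (not isolated)
Conditions: 4, (COCl)2, cat. DMF, CH2Cl2, 0 °C, evaporate; separately 21, PMe3 (1.0 M in THF, 1.05 equiv), THF, −20 → 0 °C; add 22, −20 → 0 °C; sat. aq NaHCO3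
Reagents that add atoms: none
Why: The Staudinger reaction of the electron-poor vinyl azide with PMe3 outruns attack on the enone or oxirane, the aza-ylide nitrogen is acylated by the acid chloride, and the acylaminophosphonium salt is hydrolysed in the buffered work-up (Staudinger/aza-ylide acylation) without touching a stereocentre or the tertiary OH.

**Step 11**
Reactants: 24 vinylstannane trienamide; 12 (2E,4E)-N-(2-hydroxy-5-oxocyclopent-1-en-1-yl)-5-iodopenta-2,4-dienamide
Product: 25 Manumycin G, (4S,5R,6S) in the ring numbering used here [= (1S,5S,6R)-7-oxabicyclo[4.1.0]hept-3-en-2-one numbering]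
Conditions: PdCl2(MeCN)2 (5 mol %), DMF, rt, dark
Reagents that add atoms: none
Why: Ligand-free Stille coupling of an E-vinylstannane with an E-vinyl iodide retains both geometries and is known in this family to tolerate the free quinol OH, the epoxy-enone and the acidic enol amide.

**Compound list**
1 | (E)-4-methylpent-2-enal | CC(C)/C=C/C=O | starting material
2 | triethyl 4-phosphonocrotonate | CCOC(=O)/C=C/CP(=O)(OCC)OCC | starting material
3 | ethyl (2E,4E,6E)-8-methylnona-2,4,6-trienoate | CC(C)/C=C/C=C/C=C/C(=O)OCC | intermediate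
4 | (2E,4E,6E)-8-methylnona-2,4,6-trienoic acid | CC(C)/C=C/C=C/C=C/C(=O)O | intermediate
5 | ethyl (E)-4-oxobut-2-enoate | CCOC(=O)/C=C/C=O | starting material
6 | ethyl (2E,4E)-5-iodopenta-2,4-dienoate | CCOC(=O)/C=C/C=C/I | intermediate
7 | (2E,4E)-5-iodopenta-2,4-dienoic acid | OC(=O)/C=C/C=C/I | intermediate
8 | cyclopentane-1,3-dione | O=C1CCC(=O)C1 | starting material
9 | 3-hydroxy-2-nitrocyclopent-2-en-1-one | O=C1CCC(O)=C1[N+](=O)[O-] | intermediate
10 | 2-amino-3-hydroxycyclopent-2-en-1-one hydrochloride | NC1=C(O)CCC1=O.Cl | intermediate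
11 | (2E,4E)-5-iodopenta-2,4-dienoyl chloride | O=C(Cl)/C=C/C=C/I | intermediate
12 | (2E,4E)-N-(2-hydroxy-5-oxocyclopent-1-en-1-yl)-5-iodopenta-2,4-dienamide | I/C=C/C=C/C(=O)NC1=C(O)CCC1=O | intermediate
13 | (E)-1,2-bis(tributylstannyl)ethene | CCCC[Sn](CCCC)(CCCC)/C=C/[Sn](CCCC)(CCCC)CCCC | starting material
14 | p-benzoquinone | O=C1C=CC(=O)C=C1 | starting material
15 | (E)-2-(tributylstannyl)ethenyllithium | [Li]/C=C/[Sn](CCCC)(CCCC)CCCC | intermediate
16 | 4-hydroxy-4-[(E)-2-(tributylstannyl)ethenyl]cyclohexa-2,5-dien-1-one | O=C1C=CC(O)(/C=C/[Sn](CCCC)(CCCC)CCCC)C=C1 | intermediate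
17 | rac-syn-5,6-epoxy-4-hydroxy-4-[(E)-2-(tributylstannyl)ethenyl]cyclohex-2-en-1-one (one enantiomer drawn) | O=C1C=C[C@@](O)(/C=C/[Sn](CCCC)(CCCC)CCCC)[C@@H]2O[C@@H]21 | intermediate
18 | meso-(2R,3S,4s,5R,6S)-2,3:5,6-diepoxy-4-hydroxy-4-[(E)-2-(tributylstannyl)ethenyl]cyclohexan-1-one | O=C1[C@@H]2O[C@@H]2[C@@](O)(/C=C/[Sn](CCCC)(CCCC)CCCC)[C@@H]3O[C@@H]31 | intermediate
19 | (2S,3S,4S,5R,6S)-2-azido-5,6-epoxy-3,4-dihydroxy-4-[(E)-2-(tributylstannyl)ethenyl]cyclohexan-1-one | O=C1[C@@H](N=[N+]=[N-])[C@H](O)[C@@](O)(/C=C/[Sn](CCCC)(CCCC)CCCC)[C@@H]2O[C@@H]21 | intermediate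
20 | 3-O-methanesulfonate of 19 | O=C1[C@@H](N=[N+]=[N-])[C@H](OS(C)(=O)=O)[C@@](O)(/C=C/[Sn](CCCC)(CCCC)CCCC)[C@@H]2O[C@@H]21 | intermediate
21 | (4R,5R,6S)-2-azido-5,6-epoxy-4-hydroxy-4-[(E)-2-(tributylstannyl)ethenyl]cyclohex-2-en-1-one | [N-]=[N+]=NC1=C[C@@](O)(/C=C/[Sn](CCCC)(CCCC)CCCC)[C@@H]2O[C@@H]2C1=O | intermediate
22 | (2E,4E,6E)-8-methylnona-2,4,6-trienoyl chloride | CC(C)/C=C/C=C/C=C/C(=O)Cl | intermediate
23 | (4R,5R,6S)-5,6-epoxy-4-hydroxy-4-[(E)-2-(tributylstannyl)ethenyl]-2-[(trimethyl-λ5-phosphanylidene)amino]cyclohex-2-en-1-one | CP(C)(C)=NC1=C[C@@](O)(/C=C/[Sn](CCCC)(CCCC)CCCC)[C@@H]2O[C@@H]2C1=O | intermediate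
24 | (2E,4E,6E)-N-{(4R,5R,6S)-5,6-epoxy-4-hydroxy-1-oxo-4-[(E)-2-(tributylstannyl)ethenyl]cyclohex-2-en-2-yl}-8-methylnona-2,4,6-trienamide | CC(C)/C=C/C=C/C=C/C(=O)NC1=C[C@@](O)(/C=C/[Sn](CCCC)(CCCC)CCCC)[C@@H]2O[C@@H]2C1=O | intermediate
25 | Manumycin G | CC(C)/C=C/C=C/C=C/C(=O)NC1=C[C@@](O)(/C=C/C=C/C=C/C(=O)NC2=C(O)CCC2=O)[C@@H]2O[C@@H]2C1=O | target

**Total step count:** 11. **Longest linear sequence:** 5 (steps 7 → 8 → 9 → 10 → 11, from p-benzoquinone).

**Three steps most likely to fail**

Step 9 (the new step). The electron-poor oxiranes may bind Cr(salen) poorly, giving slow turnover, a racemic background reaction with HN3, or low group selectivity.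
- The fallback uses only known chemistry. It sets out from acid 4 (and from 13 for the vinyllithium) and comes back at 24, replacing steps 7–10.
- Acid 4 is converted to 22 and coupled with commercial 2,5-dimethoxyaniline to give N-(2,5-dimethoxyphenyl)-(2E,4E,6E)-8-methylnona-2,4,6-trienamide F1.
- PhI(OAc)2 in MeOH oxidises it to the quinone monoketal 3-(trienamido)-4,4-dimethoxycyclohexa-2,5-dien-1-one F2.
- Weitz–Scheffer epoxidation under cinchona phase-transfer catalysis (t-BuOOH, NaOH, toluene, N-benzylcinchoninium chloride), followed by recrystallisation, gives the enantioenriched 5,6-epoxide of the monoketal F3.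
- Excess 15 adds to the ketone anti to the oxirane to give the syn-hydroxy-epoxide dimethyl ketal F4.
- Montmorillonite K10 in CH2Cl2 unmasks the ketone to give 24.

Step 7. Electron transfer from the vinyllithium to the quinone may give hydroquinone and a low quinol yield.
- The fallback sets out from 13 (as 15) and comes back at 16.
- Vinyllithium 15 is added to commercial 4,4-dimethoxycyclohexa-2,5-dien-1-one, which is not reducible in this way. This gives 4,4-dimethoxy-1-[(E)-2-(tributylstannyl)ethenyl]cyclohexa-2,5-dien-1-ol F5.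
- The ketal is then hydrolysed with montmorillonite K10 or aqueous oxalic acid on silica to give 16.

Step 10. The conjugated aza-ylide may be sluggish, or may be acylated at carbon.
- The fallback sets out from 21 and comes back at 24.
- Staudinger reduction with PPh3 in THF/H2O gives the isolated (4R,5R,6S)-2-amino-5,6-epoxy-4-hydroxy-4-[(E)-2-(tributylstannyl)ethenyl]cyclohex-2-en-1-one F6.
- The amine is then N-acylated with 22 and pyridine in CH2Cl2 at 0 °C.

**Further compounds**
F1 | step 9 | N-(2,5-dimethoxyphenyl)-(2E,4E,6E)-8-methylnona-2,4,6-trienamide | CC(C)/C=C/C=C/C=C/C(=O)Nc1cc(OC)ccc1OC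
F2 | step 9 | (2E,4E,6E)-N-(6,6-dimethoxy-3-oxocyclohexa-1,4-dien-1-yl)-8-methylnona-2,4,6-trienamide | CC(C)/C=C/C=C/C=C/C(=O)NC1=CC(=O)C=CC1(OC)OC
F3 | step 9 | 5,6-epoxide of F2, oxirane on the face found in 25 | CC(C)/C=C/C=C/C=C/C(=O)NC1=CC(=O)[C@@H]2O[C@@H]2C1(OC)OC
F4 | step 9 | dimethyl ketal of 24 (OH syn to oxirane) | CC(C)/C=C/C=C/C=C/C(=O)NC1=C[C@@](O)(/C=C/[Sn](CCCC)(CCCC)CCCC)[C@@H]2O[C@@H]2C1(OC)OC
F5 | step 7 | 4,4-dimethoxy-1-[(E)-2-(tributylstannyl)ethenyl]cyclohexa-2,5-dien-1-ol | COC1(OC)C=CC(O)(/C=C/[Sn](CCCC)(CCCC)CCCC)C=C1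
F6 | step 10 | (4R,5R,6S)-2-amino-5,6-epoxy-4-hydroxy-4-[(E)-2-(tributylstannyl)ethenyl]cyclohex-2-en-1-one | NC1=C[C@@](O)(/C=C/[Sn](CCCC)(CCCC)CCCC)[C@@H]2O[C@@H]2C1=O
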